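**Conventions.** Ring A carbons are written a1–a6 (a1 bears the lactone carbonyl carbon C7, a2 the diaryl ether oxygen, a3 H, a4 the pyran oxygen, a5 the pyran CH=, a6 OH). Ring B carbons are written b1–b6 (b1 OMe, b2 OH, b3 H, b4 the ether oxygen, b5 the ester oxygen, b6 prenyl). Compounds 1–38 are numbered as in the steps and in the compound list. ArB = 4-methoxy-2,5-bis(methoxymethoxy)-3-(3-methylbut-2-en-1-yl)phenyl, that is, ring B bonded through b4 with b2 and b5 as MOM ethers.

## Analysis of the target

Garcinisidone B (38) is a depsidone: ring A and ring B are joined by a diaryl ether oxygen (a2–O–b4) and by an ester (a1–C7(=O)–O–b5), which together close a seven-membered dioxepinone. Ring A is fully substituted except at a3 and carries a 2,2-dimethyl-2H-pyran fused across a4/a5; ring B is pentasubstituted, with OMe, OH and prenyl around the two bridging oxygens. There is no stereocentre, so every difficulty is one of regiochemistry and functional-group tolerance. The sensitive groups are the aryl ester (hydride, nucleophiles), the chromene and prenyl double bonds (protic acid and electrophiles, with hydrogenolysis excluded), the prenyl group next to the b5 oxygen (acid-induced chroman formation once b5 is free), the para-dioxygenated ring B (air oxidation when b2 and b5 are free) and the 2,4,6-trioxygenated benzoic acid that precedes the lactone (protodecarboxylation). The hard points are the order of six different substituents on ring A, in particular the direction of pyran fusion (a4/a5 and not a3/a4), and a diaryl ether between two electron-rich, ortho-substituted rings, for which substitution chemistry is weak. The strategy rests on reading ring A as a resorcinol mono-aryl ether: hydroxyl on a6, a carbon substituent ortho to it on a1, the aryloxy group meta to it on a2, hydrogen on a3, and a4/a5 as the two alkene carbons of a cyclic enol ether. This is the substitution code that a vinylketene–ynol ether benzannulation leaves behind, so ring A can be built from a pyranone and an alkyne that already carries ring B on its oxygen.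

## Retrosynthetic reasoning

**Lactone.** The last bond cut is the ester bond C7–O(b5) of 38, which leads to seco acid 37 and, behind it, to the bis-MOM acid 36. The cut is placed here because a 2-aryloxybenzoic acid whose phenol partner sits ortho to the ether oxygen closes to the seven-membered aryl ester by plain dehydrative lactonisation. Only the b5 hydroxyl can reach C7, so b2 and b5 need no differentiation and share one protecting group. The forward step has to activate a doubly ortho-substituted salicylic acid without intermolecular acylation of the a6 and b2 hydroxyls.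

**Oxidation level of C7 and the chromene.** Acid 36 is traced through aldehyde 35 and diol 34 to silyl ether 33. C7 is carried as a silyloxymethyl group because the ring-forming step needs an electron-rich alkyne and would not accept an ester on it. The chromene double bond of 33 is traced to the ketone of chromanone 31 (through alcohol 32), since that carbonyl is what the pyranone building block leaves at this position. Reduction and dehydration must come before C7 is oxidised, because neither an acid nor the lactone would survive the hydride.

**Ring A (key disconnection).** Chromanone 31 is cut at a1–a6, a2–a3 and a5–a6, which gives diazo ketone 9 and ynol ether 27. The fourth ring bond that is new relative to 9, a3–a4, comes from the 1,2-shift of the Wolff rearrangement. The cut is made here for three reasons. First, the a2–O bond is never formed by substitution: a2 is simply the oxygen-bearing alkyne carbon of 27, so the hindered diaryl ether problem disappears. Second, the pyran fusion is fixed, because a4 and a5 are the ring alkene carbons of 9. Third, the a6 hydroxyl arrives free and hydrogen-bonded, while all other oxygens are protected. The forward reaction must generate vinylketene 28, combine it with 27 in the correct orientation to give 29, and carry 29 through ring opening (30) and ring closure.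

**Diazo ketone 9.** 9 is traced to methyl ketone 7 by diazo transfer through the trifluoroacetyl derivative 8, 7 to acid 5 through acid chloride 6 (Negishi acylation), and 5 to ester 4. Ester 4 is the acid-cyclised Claisen product (through 3) of the commodity chemicals 1 and 2. The shorter textbook path, acylation of a simple diazoalkane with 6, is not taken: the ring alkene of 6 carries an acyl group on each carbon and would compete as a dipolarophile. The forward sequence must enolise 7 at the acetyl methyl and not at the ring methylene.

**Ynol ether 27.** 27 is cut at the silyl ether (26) and at the propargylic C–C bond, which leads to lithium acetylide 25 and a hydroxymethylation. Acetylide 25 is traced to dichlorovinyl ether 24, that is, to phenol 21 and 22 (through 23). This uses the phenol oxygen as the nucleophile and brings in both alkyne carbons in one piece.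

**Phenol 21.** Phenol 21 is traced to its silyl ether 20, and the prenyl group of 20 is cut at b6, which leads to arylcopper 19 (from aryllithium 18) and 17, that is, to silyl ether 16 and behind it phenol 15. The position is the one flanked by OMOM and OMe, so directed metalation finds it. The b4 oxygen of 15 is traced through boronate 14 and aryllithium 13 to bromide 12, which is made from bis-MOM ether 11 and methoxyhydroquinone 10. Bromination is placed before the prenylation because the position para to OMe is then the clear electronic preference and no alkene is present.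

## Alternatives that were turned down

Alternative 1: aryne, phenoxide and carbon dioxide three-component coupling.
- Disconnection: a2–O and a1–C7 in one operation. Ring A enters as the aryne that fluoride releases from the silylaryl triflate 3,5-bis(methoxymethoxy)-2-(trimethylsilyl)phenyl trifluoromethanesulfonate A1, ring B as the cesium salt of phenol 21, and C7 as carbon dioxide A2.
- Forward key step: fluoride removes the silyl group of A1 and the triflate leaves. The phenoxide oxygen adds to the aryne carbon remote from the neighbouring OMOM group, and the aryl anion formed next to that group is carboxylated by A2. This gives 2-(ArB-oxy)-4,6-bis(methoxymethoxy)benzoic acid A3; no ring is closed.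
- For: it uses 21 directly and so saves the three steps to the ynol ether. It makes the hindered diaryl ether without copper and needs no photochemistry. The regiochemistry of the aryne addition is dictated by the alkoxy group and is as secure as that of the chosen plan. To the diaryl ether acid it is the shorter route.
- Against: A3 has no pyran, and its a4 and a6 oxygens are not differentiated from each other or from the ring B MOM ethers. The pyran would have to be annulated late onto a polyphenol that carries the prenyl group and a free hydroquinone, with closure toward a3 competing with a5. The coupling itself is best established for neutral nitrogen nucleophiles that give zwitterions. A hindered anionic phenoxide is reversibly carboxylated by A2, and the aryl anion can be protonated or add to a second aryne generated from A1. In addition A1 is not a stock chemical and needs a sequence of its own.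
- Comparison: the chosen plan is longer but settles a4/a5 by construction and delivers a6 as the only free hydroxyl, so the risk is in one step and not in two.

Alternative 2: tethered pyranone Diels–Alder that forms ring A and the lactone together.
- Disconnection: a1–a2 and a3–a4. Ring A comes from a 2-pyranone (its C3 becomes a1, its C6 becomes a4) and a terminal ethynyl ether on b4, tethered through the b5 ester in 2-(ethynyloxy)-5-methoxy-4-(methoxymethoxy)-6-(3-methylbut-2-en-1-yl)phenyl 4-hydroxy-6-[(4-methoxybenzyl)oxy]-2-oxo-2H-pyran-3-carboxylate A4.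
- Forward key step: heating A4 at high dilution in a high-boiling aromatic solvent brings about the intramolecular cycloaddition and loss of A2. This gives the depsidone without the dimethylpyran, 1-hydroxy-8-methoxy-3-[(4-methoxybenzyl)oxy]-7-(methoxymethoxy)-9-(3-methylbut-2-en-1-yl)-11H-dibenzo[b,e][1,4]dioxepin-11-one A5.
- For: it forms more bonds per step than any other plan, closing ring A and the seven-membered ring at once. The tether dictates the regiochemistry, aromatisation is irreversible, and a6 arrives as free OH. On convergence at the key step it is stronger than the chosen plan.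
- Against: A4 is an aryl ester of an enolised β-keto acid and should lose the phenol as an acylketene at the temperature the cycloaddition needs. The ester must adopt its unfavourable s-cis conformation to reach a seven-membered tether. The terminal aryl ethynyl ether is fragile and has to be generated with organolithium before the ester is installed, which requires b5 to be protected orthogonally to b2 and b4. A5 still lacks the pyran, so deprotection and a regioselective chromene annulation (a5 against a3) follow.
- Comparison: the chosen plan gives up the simultaneous lactone closure but uses two robust fragments that can be made and stored, closes the lactone by routine dehydration, and has the pyran in place from the start.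

Alternative 3: one thermal Claisen cascade that places both isoprenoid units.
- Disconnection: the a5–C and O–C bonds of the pyran and the b6–C bond of the prenyl group, all on a finished depsidone. The precursor is the bis-ether 1-hydroxy-7-(methoxymethoxy)-8-[(2-methylbut-3-en-2-yl)oxy]-3-[(2-methylbut-3-yn-2-yl)oxy]-11H-dibenzo[b,e][1,4]dioxepin-11-one A6.
- Forward key step: heating A6 in a high-boiling tertiary aniline moves the propargyl unit from the a4 oxygen to a5 and closes the chromene (Claisen shift, hydrogen shift, oxa-6π closure). The 1,1-dimethylallyl group moves from the b1 oxygen to b6 as prenyl. The product is O-demethylgarcinisidone B with b2 as MOM ether A7.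
- For: both isoprenoid units are placed in one operation with no protecting-group changes around them. Each component reaction is well precedented, and the hydrogen bond from a6 OH to the carbonyl favours closure toward a5. For decorating the core it is more economical than the chosen route.
- Against: A6 presupposes the complete depsidone core, so the hard bonds (diaryl ether, ring A pattern) are not addressed. Two different tertiary ethers must be made selectively on one molecule to reach A6, the b1 ether next to an OMOM group. At the temperature required the new o-prenylphenol of A7 can cyclise to a chroman or undergo abnormal Claisen rearrangement, and tertiary allyl ethers also fragment. Afterwards the b1 hydroxyl of A7 must be methylated selectively over a6 OH.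
- Comparison: the chosen plan installs the prenyl group by directed metalation on a simple arene and the pyran as part of a building block, so neither depends on a sigmatropic shift on the sensitive lactone as in the conversion of A6 into A7; the price is a longer sequence.

Key step: step 14

Remark on the chemistry: ester 4 is not assumed to be purchasable and is made in step 1; compounds 29 and 32 are racemic, which is without consequence for the achiral target.

## Route

Step 1
Reactants: 1 mesityl oxide (4-methylpent-3-en-2-one); 2 diethyl oxalate
Product: 4 ethyl 6,6-dimethyl-4-oxo-5,6-dihydro-4H-pyran-2-carboxylate, via diketo ester 3 (not isolated)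
Conditions: NaOEt, EtOH, 0 °C to rt; then HCl, EtOH, 60 °C
Reagents that add atoms: none
Why: Crossed Claisen condensation of the methyl ketone enolate of 1 with the non-enolisable diester 2 gives 3 as its sodium enolate; acid then triggers a 6-endo oxa-Michael addition of the enol oxygen to the β,β-dimethyl enone, the classical entry to this dihydropyranone ester family.

Step 2
Reactants: 4 ethyl 6,6-dimethyl-4-oxo-5,6-dihydro-4H-pyran-2-carboxylate
Product: 5 6,6-dimethyl-4-oxo-5,6-dihydro-4H-pyran-2-carboxylic acid
Conditions: LiOH, THF–H2O, 0 °C; then 1 M HCl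
Reagents that add atoms: lithium hydroxide, [Li+].[OH-]
Why: Saponification of the activated α-alkoxyacrylate ester is fast at 0 °C; acidification recloses any ring-opened diketo acid, because the pyranone is the form that is stable in acid.

Step 3
Reactants: 5 6,6-dimethyl-4-oxo-5,6-dihydro-4H-pyran-2-carboxylic acid
Product: 7 6-acetyl-2,2-dimethyl-2,3-dihydro-4H-pyran-4-one, via acid chloride 6 (not isolated)
Conditions: (COCl)2, DMF (cat.), CH2Cl2, 0 °C to rt; then MeZnCl, Pd(PPh3)4 (cat.), THF, 0 °C to rt
Reagents that add atoms: methylzinc chloride, C[Zn]Cl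
Why: Acid chloride formation, then Negishi acylation: zerovalent palladium inserts into the acyl chloride and MeZnCl transfers the methyl group; an organozinc halide adds neither to the ring enone nor to the product ketone, as a Grignard or cuprate reagent might.

Step 4
Reactants: 7 6-acetyl-2,2-dimethyl-2,3-dihydro-4H-pyran-4-one
Product: 9 6-(2-diazoacetyl)-2,2-dimethyl-2,3-dihydro-4H-pyran-4-one, via trifluoroacetyl diketone 8 (not isolated)
Conditions: LiN(SiMe3)2, THF, −78 °C; CF3CO2CH2CF3, −78 °C; 5% aq HCl work-up; then MsN3, Et3N, H2O, MeCN, rt
Reagents that add atoms: methanesulfonyl azide, CS(=O)(=O)N=[N+]=[N-]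
Why: Detrifluoroacetylative diazo transfer: kinetic deprotonation should take the unhindered acetyl methyl of a true ketone and not the ring methylene next to the vinylogous-ester carbonyl, the enolate is trifluoroacetylated (Claisen condensation), and diazo transfer to 8 with loss of the trifluoroacetyl group gives 9. This is preferred to acylating a diazoalkane with 6, where the doubly acceptor-substituted ring alkene would compete as a dipolarophile.

Step 5
Reactants: 10 2-methoxybenzene-1,4-diol (methoxyhydroquinone)
Product: 11 2-methoxy-1,4-bis(methoxymethoxy)benzene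
Conditions: MOMCl, i-Pr2NEt, CH2Cl2, 0 °C to rt
Reagents that add atoms: chloromethyl methyl ether, COCCl
Why: O-Alkylation of both phenols to the mixed acetals; MOM is chosen because it directs the metalation of step 9 and can be removed without hydrogenation.

Step 6
Reactants: 11 2-methoxy-1,4-bis(methoxymethoxy)benzene
Product: 12 1-bromo-4-methoxy-2,5-bis(methoxymethoxy)benzene
Conditions: NBS, MeCN, 0 °C
Reagents that add atoms: N-bromosuccinimide, O=C1CCC(=O)N1Br
Why: Electrophilic aromatic bromination at the position para to OMe and ortho to an OMOM group, the most activated and least hindered site, as with 1,2,4-trialkoxybenzenes; it is done before the neighbouring position is substituted, while the OMe group can still lie in the ring plane and no alkene is present.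

Step 7
Reactants: 12 1-bromo-4-methoxy-2,5-bis(methoxymethoxy)benzene
Product: 15 4-methoxy-2,5-bis(methoxymethoxy)phenol, via aryllithium 13 (not isolated), via dimethyl arylboronate 14 (not isolated)
Conditions: n-BuLi, THF, −78 °C; B(OMe)3, −78 to 0 °C; then H2O2, NaOH, 0 °C
Reagents that add atoms: hydrogen peroxide, OO
Why: Bromine–lithium exchange, borylation and oxidative 1,2-aryl migration of the boronate replace bromine by the b4 hydroxyl without touching the MOM ethers.

Step 8
Reactants: 15 4-methoxy-2,5-bis(methoxymethoxy)phenol
Product: 16 triisopropyl[4-methoxy-2,5-bis(methoxymethoxy)phenoxy]silane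
Conditions: i-Pr3SiCl, imidazole, DMF, rt
Reagents that add atoms: chlorotriisopropylsilane, CC(C)[Si](Cl)(C(C)C)C(C)C
Why: Silylation of the phenol; the bulky silyl ether survives n-BuLi and shields its own ortho position in the next step.

Step 9
Reactants: 16 triisopropyl[4-methoxy-2,5-bis(methoxymethoxy)phenoxy]silane; 17 prenyl bromide (1-bromo-3-methylbut-2-ene)
Product: 20 triisopropyl[4-methoxy-2,5-bis(methoxymethoxy)-3-(3-methylbut-2-en-1-yl)phenoxy]silane, via aryllithium 18 (not isolated), via arylcopper 19 (not isolated)
Conditions: n-BuLi, TMEDA, THF, −78 to 0 °C; CuBr·SMe2, −78 °C; then 17, −78 °C to rt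
Reagents that add atoms: none
Why: Directed ortho-metalation removes the ring hydrogen flanked by OMOM and OMe through cooperative coordination, while the other free position lies next to the bulky, non-coordinating silyl ether. Transmetalation to copper makes the allylation SN2-selective, so that the prenyl and not the 1,1-dimethylallyl group is attached.

Step 10
Reactants: 20 triisopropyl[4-methoxy-2,5-bis(methoxymethoxy)-3-(3-methylbut-2-en-1-yl)phenoxy]silane
Product: 21 4-methoxy-2,5-bis(methoxymethoxy)-3-(3-methylbut-2-en-1-yl)phenol (ArB–OH)
Conditions: Bu4NF, THF, 0 °C; AcOH quench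
Reagents that add atoms: none
Why: Fluoride cleaves the aryl silyl ether; the MOM ethers and the prenyl group are inert.

Step 11
Reactants: 21 4-methoxy-2,5-bis(methoxymethoxy)-3-(3-methylbut-2-en-1-yl)phenol (ArB–OH); 22 trichloroethylene
Product: 24 ArB (E)-1,2-dichloroethenyl ether (ArB–O–CCl=CHCl), via dichloroacetylene 23 (not isolated)
Conditions: K2CO3, DMF, 60 °C
Reagents that add atoms: none
Why: Base eliminates HCl from 22 to give 23, to which the phenoxide adds anti to give the (E)-dichlorovinyl ether; both alkyne carbons are thus placed on the b4 oxygen with the phenol as nucleophile.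

Step 12
Reactants: 24 ArB (E)-1,2-dichloroethenyl ether
Product: 26 3-(ArB-oxy)prop-2-yn-1-ol, via lithium acetylide 25 (not isolated)
Conditions: n-BuLi (2.4 equiv), Et2O, −78 to −40 °C; (CH2O)n, −78 °C to rt; H2O
Reagents that add atoms: formaldehyde (as paraformaldehyde), C=O
Why: n-BuLi effects elimination and chlorine–lithium exchange to give 25, which adds to formaldehyde (hydroxymethylation), the established dichlorovinyl ether route to ynol ethers. The work-up is kept neutral to basic because ynol ethers hydrate under acid.

Step 13
Reactants: 26 3-(ArB-oxy)prop-2-yn-1-ol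
Product: 27 tert-butyldimethyl{[3-(ArB-oxy)prop-2-yn-1-yl]oxy}silane (ArB–O–C≡C–CH2OSiMe2t-Bu)
Conditions: t-BuMe2SiCl, imidazole, CH2Cl2, 0 °C to rt
Reagents that add atoms: tert-butylchlorodimethylsilane, CC(C)(C)[Si](C)(C)Cl
Why: Standard silylation; the silyl ether keeps the alkyne electron-rich and carries C7 at the alcohol oxidation level.

Step 14
Reactants: 9 6-(2-diazoacetyl)-2,2-dimethyl-2,3-dihydro-4H-pyran-4-one; 27 tert-butyldimethyl{[3-(ArB-oxy)prop-2-yn-1-yl]oxy}silane
Product: 31 6-(tert-butyldimethylsilyloxymethyl)-5-hydroxy-2,2-dimethyl-7-(ArB-oxy)chroman-4-one, via vinylketene 28 (not isolated), via 4-vinylcyclobutenone 29 (not isolated), via dienylketene 30 (not isolated)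
Conditions: hν (medium-pressure Hg lamp, Pyrex filter), ClCH2CH2Cl, 25 °C; then 80 °C
Reagents that add atoms: none
Why: Photolysis of 9 expels nitrogen and the oxygen-bearing ring alkene carbon shifts from the carbonyl carbon to the carbene carbon (photochemical Wolff rearrangement, making a3–a4) to give vinylketene 28. The ketene carbonyl carbon (future a6) is attacked by the oxygen-remote, nucleophilic carbon of ynol ether 27 (a1) and the ketene α carbon (a3) bonds to the oxygen-bearing alkyne carbon (a2), a [2+2] cycloaddition that gives 29. Light or warming to 80 °C opens 29 by 4π electrocyclic cleavage of the a3–a6 bond to dienylketene 30, whose ketene carbon closes onto the ring CH carbon of the pyranone (a5) by 6π electrocyclisation; enolisation then gives the hydrogen-bonded phenol 31. The closest known reaction type is the Danheiser benzannulation in its diazo ketone variant with alkoxy- and siloxyalkynes. Ring A is therefore closed by a thermal 6π electrocyclisation that forms an all-carbon six-membered ring, after the bonds a1–a6 and a2–a3 have been set in the cycloaddition. No stereocentre has to be controlled: the only one formed, the sp3 carbon of 29, is erased on ring opening, and the geometry of 30 corrects itself because the isomer that cannot cyclise recloses to 29. The selectivity needed is regiochemical, aryloxy meta and silyloxymethyl ortho to the new hydroxyl, and the donor polarisation of the ynol ether secures it, since only its β carbon is nucleophilic towards the ketene carbonyl carbon. Pyrex-filtered light is chosen to keep the aryl ether chromophores dark, and an aryl ynol ether has no β hydrogen through which it could lose a ketene by retro-ene fragmentation at 80 °C.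

Step 15
Reactants: 31 6-(tert-butyldimethylsilyloxymethyl)-5-hydroxy-2,2-dimethyl-7-(ArB-oxy)chroman-4-one
Product: 33 6-(tert-butyldimethylsilyloxymethyl)-2,2-dimethyl-7-(ArB-oxy)-2H-chromen-5-ol, via chroman-4-ol 32 (not isolated)
Conditions: NaBH4, THF–MeOH, 0 °C to rt; then PPTS (cat.), PhMe, 60 °C
Reagents that add atoms: none
Why: Hydride reduction of the hydrogen-bonded aryl ketone, then acid-catalysed E1 dehydration of the benzylic alcohol, whose cation is stabilised by two ortho oxygens and one para oxygen, so that a trace of weak acid should suffice. The stereocentre of racemic 32 is removed again.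

Step 16
Reactants: 33 6-(tert-butyldimethylsilyloxymethyl)-2,2-dimethyl-7-(ArB-oxy)-2H-chromen-5-ol
Product: 34 6-(hydroxymethyl)-2,2-dimethyl-7-(ArB-oxy)-2H-chromen-5-ol
Conditions: Bu4NF, AcOH, THF, 0 °C to rt
Reagents that add atoms: none
Why: Buffered fluoride desilylation; acetic acid keeps the medium from becoming basic enough to eliminate the o-hydroxybenzyl alcohol to a quinone methide.

Step 17
Reactants: 34 6-(hydroxymethyl)-2,2-dimethyl-7-(ArB-oxy)-2H-chromen-5-ol
Product: 35 5-hydroxy-2,2-dimethyl-7-(ArB-oxy)-2H-chromene-6-carbaldehyde
Conditions: MnO2, CH2Cl2, rt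
Reagents that add atoms: none
Why: Selective benzylic alcohol oxidation by MnO2; the product is a hydrogen-bonded salicylaldehyde and should not be over-oxidised.

Step 18
Reactants: 35 5-hydroxy-2,2-dimethyl-7-(ArB-oxy)-2H-chromene-6-carbaldehyde
Product: 36 5-hydroxy-2,2-dimethyl-7-(ArB-oxy)-2H-chromene-6-carboxylic acid
Conditions: NaClO2, NaH2PO4, 2-methyl-2-butene, t-BuOH–H2O, 0 °C to rt
Reagents that add atoms: sodium chlorite NaClO2, [Na+].[O-]Cl=O
Why: Pinnick oxidation; 2-methyl-2-butene in large excess scavenges HOCl so that the chromene, the prenyl group and the electron-rich arenes are not chlorinated.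

Step 19
Reactants: 36 5-hydroxy-2,2-dimethyl-7-(ArB-oxy)-2H-chromene-6-carboxylic acid
Product: 37 7-[2,5-dihydroxy-4-methoxy-3-(3-methylbut-2-en-1-yl)phenoxy]-5-hydroxy-2,2-dimethyl-2H-chromene-6-carboxylic acid
Conditions: ZnBr2, n-PrSH, CH2Cl2, 0 °C, argon
Reagents that add atoms: none
Why: Lewis acid-assisted thiolysis of both MOM acetals, expected to be complete within minutes at 0 °C without protic acid, which protects the prenyl group from cyclising onto the freed b5 hydroxyl and the acid from decarboxylation. 37 is kept under argon and used at once.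

Step 20
Reactants: 37 7-[2,5-dihydroxy-4-methoxy-3-(3-methylbut-2-en-1-yl)phenoxy]-5-hydroxy-2,2-dimethyl-2H-chromene-6-carboxylic acid
Product: 38 garcinisidone B
Conditions: EDC·HCl, DMAP (cat.), CH2Cl2–THF (2 mM), 0 °C to rt, argon
Reagents that add atoms: none
Why: Carbodiimide (Steglich-type) lactonisation: only the b5 hydroxyl can reach the activated carboxyl, which closes the seven-membered depsidone ring; high dilution suppresses intermolecular acylation of the a6 and b2 hydroxyls.

## Compound list

1 | mesityl oxide (4-methylpent-3-en-2-one) | CC(=O)C=C(C)C | starting material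
2 | diethyl oxalate | CCOC(=O)C(=O)OCC | starting material
3 | ethyl 6-methyl-2,4-dioxohept-5-enoate (formed as its sodium enolate) | CCOC(=O)C(=O)CC(=O)C=C(C)C | intermediate
4 | ethyl 6,6-dimethyl-4-oxo-5,6-dihydro-4H-pyran-2-carboxylate | CCOC(=O)C1=CC(=O)CC(C)(C)O1 | intermediate
5 | 6,6-dimethyl-4-oxo-5,6-dihydro-4H-pyran-2-carboxylic acid | OC(=O)C1=CC(=O)CC(C)(C)O1 | intermediate
6 | 6,6-dimethyl-4-oxo-5,6-dihydro-4H-pyran-2-carbonyl chloride | ClC(=O)C1=CC(=O)CC(C)(C)O1 | intermediate
7 | 6-acetyl-2,2-dimethyl-2,3-dihydro-4H-pyran-4-one | CC(=O)C1=CC(=O)CC(C)(C)O1 | intermediate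
8 | 2,2-dimethyl-6-(4,4,4-trifluoro-3-oxobutanoyl)-2,3-dihydro-4H-pyran-4-one | O=C(CC(=O)C(F)(F)F)C1=CC(=O)CC(C)(C)O1 | intermediate
9 | 6-(2-diazoacetyl)-2,2-dimethyl-2,3-dihydro-4H-pyran-4-one | [N-]=[N+]=CC(=O)C1=CC(=O)CC(C)(C)O1 | intermediate
10 | 2-methoxybenzene-1,4-diol (methoxyhydroquinone) | COc1cc(O)ccc1O | starting material
11 | 2-methoxy-1,4-bis(methoxymethoxy)benzene | COc1cc(OCOC)ccc1OCOC | intermediate
12 | 1-bromo-4-methoxy-2,5-bis(methoxymethoxy)benzene | COc1cc(OCOC)c(Br)cc1OCOC | intermediate
13 | [4-methoxy-2,5-bis(methoxymethoxy)phenyl]lithium | [Li]c1cc(OCOC)c(OC)cc1OCOC | intermediate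
14 | dimethyl [4-methoxy-2,5-bis(methoxymethoxy)phenyl]boronate | COB(OC)c1cc(OCOC)c(OC)cc1OCOC | intermediate
15 | 4-methoxy-2,5-bis(methoxymethoxy)phenol | COc1cc(OCOC)c(O)cc1OCOC | intermediate
16 | triisopropyl[4-methoxy-2,5-bis(methoxymethoxy)phenoxy]silane | COc1cc(OCOC)c(O[Si](C(C)C)(C(C)C)C(C)C)cc1OCOC | intermediate
17 | prenyl bromide (1-bromo-3-methylbut-2-ene) | CC(C)=CCBr | starting material
18 | {2-methoxy-3,6-bis(methoxymethoxy)-5-[(triisopropylsilyl)oxy]phenyl}lithium | [Li]c1c(OC)c(OCOC)cc(O[Si](C(C)C)(C(C)C)C(C)C)c1OCOC | intermediate
19 | {2-methoxy-3,6-bis(methoxymethoxy)-5-[(triisopropylsilyl)oxy]phenyl}copper | [Cu]c1c(OC)c(OCOC)cc(O[Si](C(C)C)(C(C)C)C(C)C)c1OCOC | intermediate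
20 | triisopropyl[4-methoxy-2,5-bis(methoxymethoxy)-3-(3-methylbut-2-en-1-yl)phenoxy]silane | COc1c(OCOC)cc(O[Si](C(C)C)(C(C)C)C(C)C)c(OCOC)c1CC=C(C)C | intermediate
21 | 4-methoxy-2,5-bis(methoxymethoxy)-3-(3-methylbut-2-en-1-yl)phenol | COc1c(OCOC)cc(O)c(OCOC)c1CC=C(C)C | intermediate
22 | trichloroethylene | ClC=C(Cl)Cl | starting material
23 | dichloroacetylene | ClC#CCl | intermediate
24 | 1-{[(E)-1,2-dichloroethenyl]oxy}-4-methoxy-2,5-bis(methoxymethoxy)-3-(3-methylbut-2-en-1-yl)benzene | COc1c(OCOC)cc(O/C(Cl)=C\Cl)c(OCOC)c1CC=C(C)C | intermediate
25 | {[4-methoxy-2,5-bis(methoxymethoxy)-3-(3-methylbut-2-en-1-yl)phenoxy]ethynyl}lithium | COc1c(OCOC)cc(OC#C[Li])c(OCOC)c1CC=C(C)C | intermediate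
26 | 3-[4-methoxy-2,5-bis(methoxymethoxy)-3-(3-methylbut-2-en-1-yl)phenoxy]prop-2-yn-1-ol | COc1c(OCOC)cc(OC#CCO)c(OCOC)c1CC=C(C)C | intermediate
27 | tert-butyl({3-[4-methoxy-2,5-bis(methoxymethoxy)-3-(3-methylbut-2-en-1-yl)phenoxy]prop-2-yn-1-yl}oxy)dimethylsilane | COc1c(OCOC)cc(OC#CCO[Si](C)(C)C(C)(C)C)c(OCOC)c1CC=C(C)C | intermediate
28 | 2-(6,6-dimethyl-4-oxo-5,6-dihydro-4H-pyran-2-yl)ethenone (pyranonyl ketene) | O=C=CC1=CC(=O)CC(C)(C)O1 | intermediate
29 | rac-2-{[(tert-butyldimethylsilyl)oxy]methyl}-4-(6,6-dimethyl-4-oxo-5,6-dihydro-4H-pyran-2-yl)-3-[4-methoxy-2,5-bis(methoxymethoxy)-3-(3-methylbut-2-en-1-yl)phenoxy]cyclobut-2-en-1-one | COc1c(OCOC)cc(OC2=C(CO[Si](C)(C)C(C)(C)C)C(=O)C2C3=CC(=O)CC(C)(C)O3)c(OCOC)c1CC=C(C)C | intermediate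
30 | (3E)-2-{[(tert-butyldimethylsilyl)oxy]methyl}-4-(6,6-dimethyl-4-oxo-5,6-dihydro-4H-pyran-2-yl)-3-[4-methoxy-2,5-bis(methoxymethoxy)-3-(3-methylbut-2-en-1-yl)phenoxy]buta-1,3-dien-1-one | COc1c(OCOC)cc(O/C(C(=C=O)CO[Si](C)(C)C(C)(C)C)=C/C2=CC(=O)CC(C)(C)O2)c(OCOC)c1CC=C(C)C | intermediate
31 | 6-{[(tert-butyldimethylsilyl)oxy]methyl}-5-hydroxy-7-[4-methoxy-2,5-bis(methoxymethoxy)-3-(3-methylbut-2-en-1-yl)phenoxy]-2,2-dimethyl-2,3-dihydro-4H-chromen-4-one | COc1c(OCOC)cc(Oc2cc3OC(C)(C)CC(=O)c3c(O)c2CO[Si](C)(C)C(C)(C)C)c(OCOC)c1CC=C(C)C | intermediate
32 | rac-6-{[(tert-butyldimethylsilyl)oxy]methyl}-7-[4-methoxy-2,5-bis(methoxymethoxy)-3-(3-methylbut-2-en-1-yl)phenoxy]-2,2-dimethyl-3,4-dihydro-2H-chromene-4,5-diol | COc1c(OCOC)cc(Oc2cc3OC(C)(C)CC(O)c3c(O)c2CO[Si](C)(C)C(C)(C)C)c(OCOC)c1CC=C(C)C | intermediate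
33 | 6-{[(tert-butyldimethylsilyl)oxy]methyl}-7-[4-methoxy-2,5-bis(methoxymethoxy)-3-(3-methylbut-2-en-1-yl)phenoxy]-2,2-dimethyl-2H-chromen-5-ol | COc1c(OCOC)cc(Oc2cc3OC(C)(C)C=Cc3c(O)c2CO[Si](C)(C)C(C)(C)C)c(OCOC)c1CC=C(C)C | intermediate
34 | 6-(hydroxymethyl)-7-[4-methoxy-2,5-bis(methoxymethoxy)-3-(3-methylbut-2-en-1-yl)phenoxy]-2,2-dimethyl-2H-chromen-5-ol | COc1c(OCOC)cc(Oc2cc3OC(C)(C)C=Cc3c(O)c2CO)c(OCOC)c1CC=C(C)C | intermediate
35 | 5-hydroxy-7-[4-methoxy-2,5-bis(methoxymethoxy)-3-(3-methylbut-2-en-1-yl)phenoxy]-2,2-dimethyl-2H-chromene-6-carbaldehyde | COc1c(OCOC)cc(Oc2cc3OC(C)(C)C=Cc3c(O)c2C=O)c(OCOC)c1CC=C(C)C | intermediate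
36 | 5-hydroxy-7-[4-methoxy-2,5-bis(methoxymethoxy)-3-(3-methylbut-2-en-1-yl)phenoxy]-2,2-dimethyl-2H-chromene-6-carboxylic acid | COc1c(OCOC)cc(Oc2cc3OC(C)(C)C=Cc3c(O)c2C(=O)O)c(OCOC)c1CC=C(C)C | intermediate
37 | 7-[2,5-dihydroxy-4-methoxy-3-(3-methylbut-2-en-1-yl)phenoxy]-5-hydroxy-2,2-dimethyl-2H-chromene-6-carboxylic acid | COc1c(O)cc(Oc2cc3OC(C)(C)C=Cc3c(O)c2C(=O)O)c(O)c1CC=C(C)C | intermediate
38 | garcinisidone B | COc1c(O)cc2c(c1CC=C(C)C)OC(=O)c1c(cc3c(c1O)C=CC(C)(C)O3)O2 | target

## Step count and risks

Total step count: 20. Longest linear sequence: 16 steps (steps 5–13 from methoxyhydroquinone 10, then steps 14–20). The diazo ketone branch (steps 1–4) joins at step 14.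

Steps least certain to work:

**Step 14 (key step).**
- What may go wrong: the pyranone enone or the electron-rich aryl ynol ether may absorb light and divert into photocycloaddition or photofragmentation. The [2+2] step may be slow because an aryloxy alkyne is less nucleophilic than the alkoxy and siloxy alkynes usually used, so that ketene dimerisation, or acylation of the product phenol by the ketene, competes.
- Fallback (from 9 and 27, back to the route at 31): generate the same vinylketene thermally and in the dark. Silver-promoted Wolff rearrangement of 9 in wet THF (PhCO2Ag, Et3N, THF–H2O) should give (6,6-dimethyl-4-oxo-5,6-dihydro-4H-pyran-2-yl)acetic acid F1, and oxalyl chloride converts it into (6,6-dimethyl-4-oxo-5,6-dihydro-4H-pyran-2-yl)acetyl chloride F2. Slow addition of F2 to 27 and Et3N in toluene at 60–80 °C dehydrochlorinates it to 28, which is trapped by 27 as 29 (the classical acid chloride–amine route to 3-alkoxycyclobutenones). Continued heating carries 29 through 30 to 31.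

**Step 4.**
- What may go wrong: enolisation at the ring methylene instead of the acetyl methyl, or base-induced ring opening of the dihydropyranone by retro-oxa-Michael elimination.
- Fallback (from 5 through acid chloride 6, back at 9, bypassing 7 and 8): acylate (trimethylsilyl)diazomethane with 6 (Me3SiCHN2, MeCN–THF, 0 °C); chloride removes the silyl group after C-acylation. No compound outside the compound list is made, so the entry for this fallback is F0. This removes the enolate problem at the cost of possible dipolar addition to the ring alkene, which the bulky silylated dipole should undergo more slowly than acylation.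

**Step 9.**
- What may go wrong: metalation at the other free ring position (between OMOM and the silyl ether), followed by silyl migration from oxygen to carbon, or incomplete metalation.
- Fallback (from 15, back at 21, omitting 16 and 20): deprotonate phenol 15 twice (n-BuLi, TMEDA, THF). The lithium phenoxide deactivates its own ortho position, so the second lithiation should go to the carbon flanked by OMOM and OMe. Transmetalation with CuBr·SMe2 and reaction with 17 then gives 21 directly, since O-alkylation of a lithium phenoxide is slow in THF at low temperature. No compound outside the compound list is made, so the entry for this fallback is F0.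

**Step 15.**
- What may go wrong: sluggish reduction of the chelated ketone, over-reduction to the chroman by hydride addition to a quinone methide, or loss of the benzylic silyl ether or of MOM groups during the acid-catalysed dehydration.
- Fallback (from 31, back at 34): mask the a6 hydroxyl and dehydrate under neutral conditions. Silylation (t-BuMe2SiOTf, 2,6-lutidine, CH2Cl2, −78 °C) gives 5-(tert-butyldimethylsilyloxy)-6-(tert-butyldimethylsilyloxymethyl)-2,2-dimethyl-7-(ArB-oxy)chroman-4-one F3. NaBH4 reduces the now unchelated ketone to the racemic bis-silyl chroman-4-ol F4. Burgess reagent (MeO2CN−SO2N+Et3, PhMe, 50 °C) dehydrates F4 to the bis-silyl chromene F5. Excess Bu4NF removes both silyl groups of F5 and gives 34.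

**Step 19.**
- What may go wrong: protodecarboxylation of the electron-rich salicylic acid, cyclisation of the prenyl group onto the freed b5 hydroxyl, and air oxidation of the free hydroquinone before the lactone is closed.
- Fallback (from 36, back at 38): take the carboxyl through the deprotection as an active ester. Esterification of 36 with pentafluorophenol (DCC, DMAP cat., CH2Cl2) gives pentafluorophenyl 5-hydroxy-2,2-dimethyl-7-(ArB-oxy)-2H-chromene-6-carboxylate F6. MOM cleavage of F6 as in step 19 gives pentafluorophenyl 7-[2,5-dihydroxy-4-methoxy-3-(3-methylbut-2-en-1-yl)phenoxy]-5-hydroxy-2,2-dimethyl-2H-chromene-6-carboxylate F7, which cannot decarboxylate. Dilute i-Pr2NEt in MeCN then lets the b5 phenoxide of F7 displace pentafluorophenoxide intramolecularly to give 38.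

## Further compounds

F1 | step 14 | (6,6-dimethyl-4-oxo-5,6-dihydro-4H-pyran-2-yl)acetic acid | OC(=O)CC1=CC(=O)CC(C)(C)O1
F2 | step 14 | (6,6-dimethyl-4-oxo-5,6-dihydro-4H-pyran-2-yl)acetyl chloride | ClC(=O)CC1=CC(=O)CC(C)(C)O1
F0 | step 4 | none | none
F0 | step 9 | none | none
F3 | step 15 | 5-[(tert-butyldimethylsilyl)oxy]-6-{[(tert-butyldimethylsilyl)oxy]methyl}-7-[4-methoxy-2,5-bis(methoxymethoxy)-3-(3-methylbut-2-en-1-yl)phenoxy]-2,2-dimethyl-2,3-dihydro-4H-chromen-4-one | COc1c(OCOC)cc(Oc2cc3OC(C)(C)CC(=O)c3c(O[Si](C)(C)C(C)(C)C)c2CO[Si](C)(C)C(C)(C)C)c(OCOC)c1CC=C(C)C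
F4 | step 15 | rac-5-[(tert-butyldimethylsilyl)oxy]-6-{[(tert-butyldimethylsilyl)oxy]methyl}-7-[4-methoxy-2,5-bis(methoxymethoxy)-3-(3-methylbut-2-en-1-yl)phenoxy]-2,2-dimethyl-3,4-dihydro-2H-chromen-4-ol | COc1c(OCOC)cc(Oc2cc3OC(C)(C)CC(O)c3c(O[Si](C)(C)C(C)(C)C)c2CO[Si](C)(C)C(C)(C)C)c(OCOC)c1CC=C(C)C
F5 | step 15 | tert-butyl{[6-{[(tert-butyldimethylsilyl)oxy]methyl}-7-[4-methoxy-2,5-bis(methoxymethoxy)-3-(3-methylbut-2-en-1-yl)phenoxy]-2,2-dimethyl-2H-chromen-5-yl]oxy}dimethylsilane | COc1c(OCOC)cc(Oc2cc3OC(C)(C)C=Cc3c(O[Si](C)(C)C(C)(C)C)c2CO[Si](C)(C)C(C)(C)C)c(OCOC)c1CC=C(C)C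
F6 | step 19 | pentafluorophenyl 5-hydroxy-7-[4-methoxy-2,5-bis(methoxymethoxy)-3-(3-methylbut-2-en-1-yl)phenoxy]-2,2-dimethyl-2H-chromene-6-carboxylate | COc1c(OCOC)cc(Oc2cc3OC(C)(C)C=Cc3c(O)c2C(=O)Oc4c(F)c(F)c(F)c(F)c4F)c(OCOC)c1CC=C(C)C
F7 | step 19 | pentafluorophenyl 7-[2,5-dihydroxy-4-methoxy-3-(3-methylbut-2-en-1-yl)phenoxy]-5-hydroxy-2,2-dimethyl-2H-chromene-6-carboxylate | COc1c(O)cc(Oc2cc3OC(C)(C)C=Cc3c(O)c2C(=O)Oc4c(F)c(F)c(F)c(F)c4F)c(O)c1CC=C(C)C
A1 | alternative 1 | 3,5-bis(methoxymethoxy)-2-(trimethylsilyl)phenyl trifluoromethanesulfonate | COCOc1cc(OCOC)c([Si](C)(C)C)c(OS(=O)(=O)C(F)(F)F)c1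
A2 | alternative 1 | carbon dioxide | O=C=O
A3 | alternative 1 | 2-[4-methoxy-2,5-bis(methoxymethoxy)-3-(3-methylbut-2-en-1-yl)phenoxy]-4,6-bis(methoxymethoxy)benzoic acid | COc1c(OCOC)cc(Oc2cc(OCOC)cc(OCOC)c2C(=O)O)c(OCOC)c1CC=C(C)C
A4 | alternative 2 | 2-(ethynyloxy)-5-methoxy-4-(methoxymethoxy)-6-(3-methylbut-2-en-1-yl)phenyl 4-hydroxy-6-[(4-methoxybenzyl)oxy]-2-oxo-2H-pyran-3-carboxylate | COc1c(OCOC)cc(OC#C)c(OC(=O)c2c(O)cc(OCc3ccc(OC)cc3)oc2=O)c1CC=C(C)C
A5 | alternative 2 | 1-hydroxy-8-methoxy-3-[(4-methoxybenzyl)oxy]-7-(methoxymethoxy)-9-(3-methylbut-2-en-1-yl)-11H-dibenzo[b,e][1,4]dioxepin-11-one | COc1c(OCOC)cc2c(c1CC=C(C)C)OC(=O)c1c(O)cc(OCc3ccc(OC)cc3)cc1O2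
A6 | alternative 3 | 1-hydroxy-7-(methoxymethoxy)-8-[(2-methylbut-3-en-2-yl)oxy]-3-[(2-methylbut-3-yn-2-yl)oxy]-11H-dibenzo[b,e][1,4]dioxepin-11-one | C=CC(C)(C)Oc1c(OCOC)cc2c(c1)OC(=O)c1c(O)cc(OC(C)(C)C#C)cc1O2
A7 | alternative 3 | O-demethylgarcinisidone B with the b1 hydroxyl free and b2 as methoxymethyl ether | Oc1c(OCOC)cc2c(c1CC=C(C)C)OC(=O)c1c(cc3c(c1O)C=CC(C)(C)O3)O2
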